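Slowness came to mind first: in both earlier runs substrate left within minutes, and the way to target did not keep up.

| flask | substrate | acid | remark | time |
|---|---|---|---|---|
| zeta | 22 mM | 0.20 mM | run made earlier |  |
| beta | 58 mM | 0.20 mM | run made earlier |  |
| south-east | 20 mM | 0.200 mM |  | 30 min |
| south | 40 mM | 0.200 mM |  | 30 min |
| north | 80 mM | 0.200 mM |  | 30 min |
| west | 150 mM | 0.200 mM |  | 30 min |

| run | time / min | target / % | side product / % | substrate / % |
|---|---|---|---|---|
| zeta | 2.00 | 6.3 | 1.7 | 27.0 |
| zeta | 5.00 | 12.6 | 0.7 | 10.5 |
| zeta | 10.0 | 15.9 | 1.7 | 2.0 |
| zeta | 15.0 | 17.9 | 0 | 4.5 |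
| zeta | 20.0 | 17.0 | 2.4 | 0.5 |
| beta | 1.50 | 3.5 | 0.9 | 16.4 |
| beta | 3.00 | 7.3 | 1.4 | 7.3 |
| beta | 6.00 | 6.8 | 0 | 2.4 |
| beta | 12.0 | 9.4 | 0.7 | 1.3 |
| beta | 20.0 | 9.2 | 1.0 | 1.9 |

(readings scatter by 1 percentage point)

- acid is the free proton; pH is minus the decimal logarithm of its molar concentration
- a reading or a percentage of target counts all its forms, free or not
- "hardly changes" means that all values lie within two and a half points (for a concentration: within two and a half percent of the largest)
- a reading of substrate is of its free form alone

- share of target in all that became target or side product for south-east, south, north, west, in this order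
- the shape of the row from first to last (hardly changes / falls all the way / falls, then rises / rises all the way / rises, then falls)

I read the last row of each table. In zeta, at 20.0 min, substrate stood at 0.5%, target at 17.0% and side product at 2.4%. So 80.1% had gone somewhere unseen. In beta the unseen part was larger, 87.9%.

Percentages hid the point, so I turned them into concentrations. I called the pool c(target) plus c(side product) in that last row: 4.27 mM in zeta and 5.92 mM in beta. The charge grew by a factor of 2.64, but the pool grew by 1.39. From these I kept 0.337, the pool exponent, the slope of ln pool against ln charge. It is rough, since each reading carries 1 percentage point.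

Then I made an assumption of my own: side product comes from target meeting a partner born with it, so the side share should go with the pool. Zeta's last row gave a side share of 12.4%, and I took it unchanged for the asked 30 min. Beta's row gave 9.80%, which shows no rise, but its side product of 1.0% carries a scatter of 1 point. Scaling zeta's share, I expected a share of target, the selectivity, of 88.0% at 20 mM and 76.4% at 150 mM.

The forecast differed. It gave 91%, 91%, 91% and 91%, a row that hardly changes, holding that “both products seem to share the same order in substrate”.

The flasks gave 88.2%, 84.6%, 80.8% and 77.3%; the row falls all the way.

    substrate + acid → weak acid + acid + target (k = 3.50 L mol⁻¹ s⁻¹)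
    weak acid ⇌ conjugate base + acid, settled at all times (K = 1.60 × 10⁻⁵ M)
    weak acid + target → side product (k = 0.0280 L mol⁻¹ s⁻¹)
    substrate + target ⇌ idle adduct, settled at all times (K = 76.0 L mol⁻¹)
    substrate → weak acid + target (k = 4.40 × 10⁻⁴ s⁻¹)
    2 substrate → homo dimer (k = 0.440 L mol⁻¹ s⁻¹)

Weak acid is born with target, and side product takes one of each. In west, the homo dimer route together with the early reading kept the share at 77.3%: without that route it stood at 30.6%, and ten times later at 19.6%. Scaling south-east's side share of 11.8% by the pool exponent gave a target share of 81.2% for north, against 80.8%, and 76.7% for west, against 77.3%.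

(The numbers in the tables come from a simulation with constants of no real substance; noise was put on by code.)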